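The ratio I carry through this flask is the adduct constant times [released group], which says how much reagent sits as idle adduct for each free reagent, since released group is what the scavenger removes.

all flasks: substrate 20 mM; reagent 1.00 equiv; free catalyst 0.5 mol%; time 30 h
- south-west: scavenger 0.800 equiv
- north-east: scavenger 1.00 equiv

    reagent + free catalyst ⇌ catalyst intermediate A (K1 = 24.7 L mol⁻¹, k1 = 369 L mol⁻¹ min⁻¹)
    substrate + catalyst intermediate A ⇌ catalyst intermediate B (K2 = 18.5 L mol⁻¹, k2 = 11.8 L mol⁻¹ min⁻¹)
    catalyst intermediate B ⇌ released group + catalyst intermediate C (K3 = 0.017 M, k3 = 1.63 min⁻¹)
    catalyst intermediate C ⇌ free catalyst + target (K4 = 0.021 M, k4 = 56.3 min⁻¹)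
    reagent + released group ⇌ idle adduct, settled at all times (K5 = 17 L mol⁻¹)
    scavenger + released group → scavenged by-product (k6 = 2.40 L mol⁻¹ min⁻¹)
    crystals ⇌ target, rate k7*(cs7 - [target]) while solid is left; crystals form when [target] > cs7 (cs7 = 12 mM, k7 = 0.135 min⁻¹)
    substrate + target → side product (k8 = 0.0611 L mol⁻¹ min⁻¹)

- a species is counted by the substrate in it: one side product counts as two
- amounts and yields of target count crystals too
- amounts and yields of released group count idle adduct too
- given per volume of solution although it is solid: crystals
- run time (south-west): 30 h

- part of the substrate that has reacted at the end, south-west
- part of the substrate that has reacted at the end, north-east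
- what raising the equivalents of scavenger from its lowest to its highest value here does to the part of the substrate that has reacted (changes below 5 percentage points count as none) (it rises / no change / it falls)

I turn the question round: for the scavenger to shift the reacted part by 5 percentage points, the two charges must hold [released group] at levels that differ in the catalytic flow by a share of that order. Released group has two ways to act: it holds reagent as idle adduct as [released group] nears 58.8 mM, and it turns catalyst intermediate C back as it nears 587 mM, where return matches forward release of target. The first level is lower, so I reckon against it.

To get [released group], I start from the catalyst. At the start, the step-one constant times [reagent] is 0.49, so a share of 0.331, about a third, of the catalyst sits as catalyst intermediate A. Its reaction with substrate then gives a flow of 0.00780 mM min⁻¹, taken at the charged concentrations and with the way back ignored. Over 30 h that flow amounts to 14.0 mM, less than the 16.0 mM of scavenger in south-west, so by this reckoning scavenger remains there throughout. In the quasi-steady state, released group is made as fast as the pseudo-first-order capture removes it, so its level is the flow divided by the capture constant times [scavenger].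

| flask | [released group] | adduct constant × level | its logarithm, base ten |
|---|---|---|---|
| south-west | 0.203 mM | 0.00345 | −2.46 |
| north-east | 0.163 mM | 0.00276 | −2.56 |

That product is the margin: the level of free released group as a fraction of the level at which idle adduct matches free reagent. The two flasks differ in it by 0.0691 %, far below 5 points, so I commit to no change.

The forecast gives 45 % for south-west, 46 % for north-east and no change, on the grounds that “both scavenger loadings are far in excess of the released group formed”.

The simulation gives 46.5 % for south-west and 46.6 % for north-east, a change of 0.05 points, so no change. At 30.0 h, [released group] reads 0.0863 mM in south-west and 0.0618 mM in north-east, which puts the south-west margin at 0.00147, less than the 0.00345 I reckoned for that flask. The neighbour of north-east charged with 2 mol% of free catalyst reaches 81.0 % reacted, and its [released group] of 0.0806 mM at 30.0 h gives a margin of 0.00137, also less than 0.00345.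

The rate constants come from no measurement; no experiment stands behind them.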